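**Assumption:** the SMILES carries no stereodescriptor and the molecule has no stereocentre; the only possible stereo element, the ring A–ring B biaryl axis, is unspecified, so the route uses no axial control and delivers the compound as drawn.

## Retrosynthetic overview

1. Target ⇒ global O-debenzylation (last) of an octabenzyl aryl sulfate salt ⇒ O-sulfation of the single free phenol of terphenyl 9.
2. Terphenyl 9 ⇒ ring A–ring B bond by Suzuki–Miyaura coupling of iodophenol 8 (ring A) with biphenyl boronate 6 (rings B and C).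
3. Boronate 6 ⇒ mono-iodination and borylation of symmetrical hexakis(benzyloxy)biphenyl 3 ⇒ Ullmann homocoupling of iodide 2 (ring B–ring C bond).
4. No ring is built: all three arenes are bought as phloroglucinol benzyl ethers (1 and 7). Order of joining: B–C, then A–B, then sulfate, then deprotection.

## Route

Step 1
Reactants: 1 1,3,5-tris(benzyloxy)benzene
Product: 2 1,3,5-tris(benzyloxy)-2-iodobenzene
Conditions: NIS (1.05 equiv), CH2Cl2, 0 °C → rt, dark
Reagents that add atoms: N-iodosuccinimide, O=C1CCC(=O)N1I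
Why: Electrophilic aromatic iodination of a very electron-rich arene whose three ring CH positions are equivalent; the first iodine deactivates the ring, so mono-iodination is clean.

Step 2
Reactants: 2 1,3,5-tris(benzyloxy)-2-iodobenzene (two molecules)
Product: 3 2,2',4,4',6,6'-hexakis(benzyloxy)-1,1'-biphenyl
Conditions: Cu powder (activated, 5 equiv), neat melt, 210 °C, Ar
Reagents that add atoms: none
Why: Classical Ullmann reductive homocoupling of an aryl iodide on copper metal forms the symmetrical tetra-ortho-oxygenated B–C biaryl; benzyl ethers tolerate the neutral aprotic melt and the symmetrical product has no stereo element.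

Step 3
Reactants: 3 2,2',4,4',6,6'-hexakis(benzyloxy)-1,1'-biphenyl
Product: 4 2,2',4,4',6,6'-hexakis(benzyloxy)-3-iodo-1,1'-biphenyl
Conditions: NIS (0.8 equiv, slow addition), CH2Cl2, −20 → 0 °C; unreacted 3 recycled
Reagents that add atoms: N-iodosuccinimide, O=C1CCC(=O)N1I
Why: Electrophilic aromatic iodination; the four ring CH positions of 3 are equivalent, so only one mono-iodide can form, and sub-stoichiometric NIS limits the statistical 3,3'-diiodide.

Step 4
Reactants: 4 2,2',4,4',6,6'-hexakis(benzyloxy)-3-iodo-1,1'-biphenyl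
Product: 6 2-[2,2',4,4',6,6'-hexakis(benzyloxy)-1,1'-biphenyl-3-yl]-4,4,5,5-tetramethyl-1,3,2-dioxaborolane, via biphenylylmagnesium chloride 5 (not isolated)
Conditions: iPrMgCl·LiCl (1.3 equiv), THF, −15 → 0 °C; then iPrOBpin (2 equiv), 0 °C → rt; aq NH4Cl
Reagents that add atoms: 2-isopropoxy-4,4,5,5-tetramethyl-1,3,2-dioxaborolane, CC(C)OB1OC(C)(C)C(C)(C)O1; isopropylmagnesium chloride–lithium chloride, CC(C)[Mg]Cl.[Li+].[Cl-] (Mg and Cl are held only in intermediate 5)
Why: Iodine–magnesium exchange is fast for an aryl iodide flanked by two alkoxy groups and leaves benzyl ethers untouched; the aryl Grignard is then trapped by the borate ester to give the pinacol boronate.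

Step 5
Reactants: 7 3,5-bis(benzyloxy)phenol
Product: 8 3,5-bis(benzyloxy)-2-iodophenol
Conditions: NIS (1.0 equiv), CH2Cl2, −40 → 0 °C; chromatography
Reagents that add atoms: N-iodosuccinimide, O=C1CCC(=O)N1I
Why: Electrophilic aromatic iodination of the phenol; the position between OH and OBn is favoured statistically (two sites) and sterically over the one between two OBn groups, and the minor 4-iodo isomer is removed by chromatography.

Step 6
Reactants: 6 2-[2,2',4,4',6,6'-hexakis(benzyloxy)-1,1'-biphenyl-3-yl]-4,4,5,5-tetramethyl-1,3,2-dioxaborolane; 8 3,5-bis(benzyloxy)-2-iodophenol (1.5 equiv)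
Product: 9 2',4,4',6,6'-pentakis(benzyloxy)-3'-[2,4,6-tris(benzyloxy)phenyl]-1,1'-biphenyl-2-ol
Conditions: Pd(OAc)2 (10 mol%), SPhos (20 mol%), K3PO4 (4 equiv), degassed toluene/H2O 10:1, 100 °C; aq NH4Cl work-up
Reagents that add atoms: none
Why: Suzuki–Miyaura coupling with the bulky, electron-rich biaryl phosphine SPhos, a ligand class that delivers tetra-ortho-substituted biaryls, forms the A–B bond; the phenol (as phenoxide) and benzyl ethers are inert, and the new axis is formed without control because none is specified.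

Step 7
Reactants: 9 2',4,4',6,6'-pentakis(benzyloxy)-3'-[2,4,6-tris(benzyloxy)phenyl]-1,1'-biphenyl-2-ol
Product: 11 sodium 2',4,4',6,6'-pentakis(benzyloxy)-3'-[2,4,6-tris(benzyloxy)phenyl]-1,1'-biphenyl-2-yl sulfate, via pyridinium aryl sulfate 10 (not isolated)
Conditions: SO3·pyridine (5 equiv), pyridine, 50 °C; then aq NaHCO3; extraction, SiO2 (CH2Cl2/MeOH)
Reagents that add atoms: sulfur trioxide–pyridine complex, O=S(=O)([O-])[n+]1ccccc1; sodium hydrogen carbonate, [Na+].OC([O-])=O
Why: O-sulfation of the only free hydroxyl by the SO3–amine complex; the counter-ion is exchanged to sodium because pyridine would inhibit the palladium-catalysed debenzylation that follows.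

Step 8
Reactants: 11 sodium 2',4,4',6,6'-pentakis(benzyloxy)-3'-[2,4,6-tris(benzyloxy)phenyl]-1,1'-biphenyl-2-yl sulfate
Product: 13 2',4,4',6,6'-pentahydroxy-3'-(2,4,6-trihydroxyphenyl)-1,1'-biphenyl-2-yl hydrogen sulfate (CNP0244954.0), via sodium salt of the target 12 (not isolated)
Conditions: H2 (1 atm), 10% Pd/C, THF/MeOH 1:1, rt; filter under Ar; HCl (1.0 equiv, aq), 0 °C; Sephadex LH-20 (MeOH), freeze-dry
Reagents that add atoms: none
Why: Catalytic hydrogenolysis cleaves all eight benzyl ethers while the aryl sulfate monoester anion is inert to H2 on palladium; one equivalent of cold acid then gives the hydrogen sulfate, which is desalted and kept cold because the free acid is hydrolytically labile.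

## Compound list

1 | 1,3,5-tris(benzyloxy)benzene | c1c(OCc2ccccc2)cc(OCc2ccccc2)cc1OCc1ccccc1 | starting material
2 | 1,3,5-tris(benzyloxy)-2-iodobenzene | Ic1c(OCc2ccccc2)cc(OCc2ccccc2)cc1OCc1ccccc1 | intermediate
3 | 2,2',4,4',6,6'-hexakis(benzyloxy)-1,1'-biphenyl | C(c1ccccc1)Oc1cc(OCc2ccccc2)cc(OCc2ccccc2)c1-c1c(OCc2ccccc2)cc(OCc2ccccc2)cc1OCc1ccccc1 | intermediate
4 | 2,2',4,4',6,6'-hexakis(benzyloxy)-3-iodo-1,1'-biphenyl | Ic1c(OCc2ccccc2)cc(OCc2ccccc2)c(-c2c(OCc3ccccc3)cc(OCc3ccccc3)cc2OCc2ccccc2)c1OCc1ccccc1 | intermediate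
5 | [2,2',4,4',6,6'-hexakis(benzyloxy)-1,1'-biphenyl-3-yl]magnesium chloride (LiCl complex in solution) | Cl[Mg]c1c(OCc2ccccc2)cc(OCc2ccccc2)c(-c2c(OCc3ccccc3)cc(OCc3ccccc3)cc2OCc2ccccc2)c1OCc1ccccc1 | intermediate (not isolated)
6 | 2-[2,2',4,4',6,6'-hexakis(benzyloxy)-1,1'-biphenyl-3-yl]-4,4,5,5-tetramethyl-1,3,2-dioxaborolane | CC1(C)OB(OC1(C)C)c1c(OCc2ccccc2)cc(OCc2ccccc2)c(-c2c(OCc3ccccc3)cc(OCc3ccccc3)cc2OCc2ccccc2)c1OCc1ccccc1 | intermediate
7 | 3,5-bis(benzyloxy)phenol | Oc1cc(OCc2ccccc2)cc(OCc2ccccc2)c1 | starting material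
8 | 3,5-bis(benzyloxy)-2-iodophenol | Oc1cc(OCc2ccccc2)cc(OCc2ccccc2)c1I | intermediate
9 | 2',4,4',6,6'-pentakis(benzyloxy)-3'-[2,4,6-tris(benzyloxy)phenyl]-1,1'-biphenyl-2-ol (ring A carries the free OH; rings B and C fully benzylated) | Oc1cc(OCc2ccccc2)cc(OCc2ccccc2)c1-c1c(OCc2ccccc2)cc(OCc2ccccc2)c(-c2c(OCc3ccccc3)cc(OCc3ccccc3)cc2OCc2ccccc2)c1OCc1ccccc1 | intermediate
10 | pyridinium 2',4,4',6,6'-pentakis(benzyloxy)-3'-[2,4,6-tris(benzyloxy)phenyl]-1,1'-biphenyl-2-yl sulfate | [O-]S(=O)(=O)Oc1cc(OCc2ccccc2)cc(OCc2ccccc2)c1-c1c(OCc2ccccc2)cc(OCc2ccccc2)c(-c2c(OCc3ccccc3)cc(OCc3ccccc3)cc2OCc2ccccc2)c1OCc1ccccc1.c1cc[nH+]cc1 | intermediate (not isolated)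
11 | sodium 2',4,4',6,6'-pentakis(benzyloxy)-3'-[2,4,6-tris(benzyloxy)phenyl]-1,1'-biphenyl-2-yl sulfate | [Na+].[O-]S(=O)(=O)Oc1cc(OCc2ccccc2)cc(OCc2ccccc2)c1-c1c(OCc2ccccc2)cc(OCc2ccccc2)c(-c2c(OCc3ccccc3)cc(OCc3ccccc3)cc2OCc2ccccc2)c1OCc1ccccc1 | intermediate
12 | sodium 2',4,4',6,6'-pentahydroxy-3'-(2,4,6-trihydroxyphenyl)-1,1'-biphenyl-2-yl sulfate | [Na+].[O-]S(=O)(=O)Oc1cc(O)cc(O)c1-c1c(O)cc(O)c(-c2c(O)cc(O)cc2O)c1O | intermediate (not isolated)
13 | 2',4,4',6,6'-pentahydroxy-3'-(2,4,6-trihydroxyphenyl)-1,1'-biphenyl-2-yl hydrogen sulfate | O=S(=O)(O)Oc1cc(O)cc(O)c1-c1c(O)cc(O)c(-c2c(O)cc(O)cc2O)c1O | target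

## Step count and risks

Total steps: 8. Longest linear sequence: 7 (steps 1, 2, 3, 4, 6, 7, 8 from compound 1); step 5 is a one-step branch from compound 7.

**Step 6 (tetra-ortho Suzuki coupling).** The hindered, electron-rich boronate 6 may protodeboronate back to 3, and the free iodophenol 8 may couple slowly. The fallback reverses the polarity and masks the phenol, so that the valuable biphenyl is the electrophile and the cheap ring A partner is used in excess. It sets out from 8 and uses iodobiphenyl 4 from step 3 as partner. Compound 8 is treated with MOMCl and iPr2NEt in CH2Cl2 to give 1,5-bis(benzyloxy)-2-iodo-3-(methoxymethoxy)benzene F1. Palladium-catalysed borylation (PdCl2(CH3CN)2, SPhos, pinacolborane, Et3N, dioxane, 80 °C) converts it into 2-[2,4-bis(benzyloxy)-6-(methoxymethoxy)phenyl]-4,4,5,5-tetramethyl-1,3,2-dioxaborolane F2. F2 (2–3 equiv) is coupled with 4 (Pd(OAc)2, SPhos, K3PO4, toluene/H2O, 100 °C) to give the MOM-protected terphenyl 2',4,4',6,6'-pentakis(benzyloxy)-2-(methoxymethoxy)-3'-[2,4,6-tris(benzyloxy)phenyl]-1,1'-biphenyl F3. HCl in MeOH/THF at rt removes the MOM group, and the route is rejoined at 9.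

**Step 2 (Ullmann homocoupling).** An unactivated, di-ortho-alkoxy aryl iodide at 210 °C may give reduction to 1 or partial loss of benzyl groups. The fallback replaces the copper-mediated reductive coupling by a palladium-catalysed Negishi cross-coupling of two halves of the same iodide. It sets out from 2. Half of 2 is exchanged with iPrMgCl·LiCl (THF, −15 → 0 °C) to [2,4,6-tris(benzyloxy)phenyl]magnesium chloride F4. ZnCl2 transmetalates it to [2,4,6-tris(benzyloxy)phenyl]zinc chloride F5. F5 is coupled with the other half of 2 (Pd2(dba)3, RuPhos, THF/NMP, 70 °C), and the route is rejoined at 3.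

**Step 3 (statistical mono-iodination).** The two rings of 3 react independently, so 3, 4 and the diiodide may form an inseparable mixture. The fallback builds the iodobiphenyl by a mono-selective cross-coupling instead and bypasses 3. It sets out from 2. One portion of 2 is borylated (PdCl2(CH3CN)2, SPhos, pinacolborane, Et3N, dioxane, 80 °C) to 2-[2,4,6-tris(benzyloxy)phenyl]-4,4,5,5-tetramethyl-1,3,2-dioxaborolane F6. A second portion is iodinated again (NIS, cat. CF3CO2H, CH2Cl2, rt) to 1,3,5-tris(benzyloxy)-2,4-diiodobenzene F7. Suzuki–Miyaura coupling of F6 with an excess of F7 (3 equiv; Pd(OAc)2, SPhos, K3PO4, toluene/H2O, 90 °C) gives the mono-coupled product, helped by the greater hindrance of the second site; the excess diiodide is recovered and the route is rejoined at 4.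

## Further compounds

F1 | step 6 | 1,5-bis(benzyloxy)-2-iodo-3-(methoxymethoxy)benzene | COCOc1cc(OCc2ccccc2)cc(OCc2ccccc2)c1I
F2 | step 6 | 2-[2,4-bis(benzyloxy)-6-(methoxymethoxy)phenyl]-4,4,5,5-tetramethyl-1,3,2-dioxaborolane | COCOc1cc(OCc2ccccc2)cc(OCc2ccccc2)c1B1OC(C)(C)C(C)(C)O1
F3 | step 6 | 2',4,4',6,6'-pentakis(benzyloxy)-2-(methoxymethoxy)-3'-[2,4,6-tris(benzyloxy)phenyl]-1,1'-biphenyl | COCOc1cc(OCc2ccccc2)cc(OCc2ccccc2)c1-c1c(OCc2ccccc2)cc(OCc2ccccc2)c(-c2c(OCc3ccccc3)cc(OCc3ccccc3)cc2OCc2ccccc2)c1OCc1ccccc1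
F4 | step 2 | [2,4,6-tris(benzyloxy)phenyl]magnesium chloride | Cl[Mg]c1c(OCc2ccccc2)cc(OCc2ccccc2)cc1OCc1ccccc1
F5 | step 2 | [2,4,6-tris(benzyloxy)phenyl]zinc chloride | Cl[Zn]c1c(OCc2ccccc2)cc(OCc2ccccc2)cc1OCc1ccccc1
F6 | step 3 | 2-[2,4,6-tris(benzyloxy)phenyl]-4,4,5,5-tetramethyl-1,3,2-dioxaborolane | CC1(C)OB(OC1(C)C)c1c(OCc2ccccc2)cc(OCc2ccccc2)cc1OCc1ccccc1
F7 | step 3 | 1,3,5-tris(benzyloxy)-2,4-diiodobenzene | Ic1c(OCc2ccccc2)cc(OCc2ccccc2)c(I)c1OCc1ccccc1
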